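**Retrosynthetic overview**
1. Feature: with the quinone ring numbered C1(=O)–C2(OAc)–C3(Ar)–C4(=O)–C5(H)–C6(Ar), the four neighbouring carbons C1–C4 carry O, O, aryl, O. This is the four-carbon core of a squaric ester in which one oxygen has been exchanged for the aryl group; only the two-carbon unit C5–C6, a 1-arylvinyl group, is missing.
2. Target 16 ⇐ 15 (debenzylation) ⇐ 14 (O-acetylation at C2–OH) ⇐ 13 (hydrolysis of the C2 vinylogous methyl ester) ⇐ hydroquinone 12 (oxidation).
3. 12 ⇐ 4-(1-arylvinyl)-4-hydroxycyclobutenone 9 by thermal ring expansion: the σ bond between the carbinol carbon (quinone C1) and the carbonyl carbon (quinone C4) opens, then the C4–C5 bond closes. This is the only ring formed in the route; both benzene rings are bought.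
4. 9 ⇐ cyclobutenedione 5 + 1-arylvinyllithium 8 (C1–C6 bond; 8 by Shapiro reaction from ketone 6). 5 ⇐ dimethyl squarate 2 + aryllithium 3 from bromide 1 (C3–aryl bond).

Key step: step 5

Remark on the chemistry: the target has no stereocentre and no stereogenic double bond, so it is one achiral compound and no enantioselective step is needed. The carbinol stereocentres of 4 and 9 form racemic and are erased in steps 2 and 5.

**Step 1**
Reactants: 1 1-(benzyloxy)-4-bromobenzene; 2 dimethyl squarate
Product: 4 4-[4-(benzyloxy)phenyl]-4-hydroxy-2,3-dimethoxycyclobut-2-en-1-one (racemic), via [4-(benzyloxy)phenyl]lithium 3 (not isolated)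
Conditions: n-BuLi (1.05 equiv), THF, −78 °C; cannulate into 2, THF, −78 °C; aq. NH4Cl at −78 °C
Reagents that add atoms: none
Why: Bromine–lithium exchange followed by 1,2-addition of the aryllithium to one of the two equivalent squarate carbonyls should stop at mono-addition because the remaining carbonyl is a deactivated vinylogous ester; the carbinol stereocentre forms racemic and is removed in step 2.

**Step 2**
Reactants: 4 4-[4-(benzyloxy)phenyl]-4-hydroxy-2,3-dimethoxycyclobut-2-en-1-one
Product: 5 3-[4-(benzyloxy)phenyl]-4-methoxycyclobut-3-ene-1,2-dione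
Conditions: conc. HCl (cat.), CH2Cl2, rt
Reagents that add atoms: water, O
Why: Acid-catalysed ionisation of the tertiary benzylic alcohol gives a methoxy-stabilised cyclobutenyl cation that is hydrolysed at its oxocarbenium carbon with loss of methanol (the standard squarate-adduct-to-cyclobutenedione conversion), and the aryl benzyl ether should tolerate brief contact with HCl at room temperature.

**Step 3**
Reactants: 6 4'-(benzyloxy)acetophenone
Product: 7 N'-{(1E)-1-[4-(benzyloxy)phenyl]ethylidene}-2,4,6-triisopropylbenzenesulfonohydrazide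
Conditions: 2,4,6-triisopropylbenzenesulfonohydrazide, conc. HCl (cat.), MeOH, rt
Reagents that add atoms: 2,4,6-triisopropylbenzenesulfonohydrazide, CC(C)c1cc(C(C)C)c(S(=O)(=O)NN)c(C(C)C)c1
Why: Acid-catalysed hydrazone condensation of the aryl methyl ketone should give the (E)-trisylhydrazone, whose methyl group lies syn to the sulfonylated nitrogen as the Shapiro deprotonation requires.

**Step 4**
Reactants: 7 N'-{(1E)-1-[4-(benzyloxy)phenyl]ethylidene}-2,4,6-triisopropylbenzenesulfonohydrazide (1.3 equiv); 5 3-[4-(benzyloxy)phenyl]-4-methoxycyclobut-3-ene-1,2-dione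
Product: 9 2-[4-(benzyloxy)phenyl]-4-{1-[4-(benzyloxy)phenyl]ethenyl}-4-hydroxy-3-methoxycyclobut-2-en-1-one (racemic), via 1-[4-(benzyloxy)phenyl]vinyllithium 8 (not isolated)
Conditions: n-BuLi (2.0 equiv per 7, titrated), THF, −78 → 0 °C until N2 evolution ends; then 5, THF, −78 °C; aq. NH4Cl
Reagents that add atoms: none
Why: Shapiro reaction: the N,C-dianion loses sulfinate and N2 at 0 °C to give the 1-arylvinyllithium (the hindered trisyl group blocks ortho-lithiation), which adds 1,2 to the ketone-like carbonyl flanking C–OMe of 5 rather than to the carbonyl that terminates the vinylogous ester MeO–C=C–C=O; the carbinol stereocentre forms racemic and is destroyed in step 5.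

**Step 5**
Reactants: 9 2-[4-(benzyloxy)phenyl]-4-{1-[4-(benzyloxy)phenyl]ethenyl}-4-hydroxy-3-methoxycyclobut-2-en-1-one
Product: 12 3,6-bis[4-(benzyloxy)phenyl]-2-methoxybenzene-1,4-diol, via dienylketene 10 (not isolated), via cyclohexadienone 11 (not isolated)
Conditions: degassed PhMe (ca. 0.02 M), 110 °C, Ar
Reagents that add atoms: none
Why: Heating opens the cyclobutenone σ bond between the carbonyl and carbinol carbons in a conrotatory 4π electrocyclic reaction to the (Z)-dienylketene 10; the donor hydroxyl rotates outward, which places the 1-arylvinyl group inward, cis to the ketene-bearing carbon. The ketene C=C, the enol C=C and the styrenyl C=C then form a cis-hexatriene that closes by a thermal disrotatory 6π electrocyclisation, joining the ketene carbon (quinone C4) to the vinyl CH2 (quinone C5) and giving the six-membered carbocycle as cyclohexa-2,4-dienone 11. Enolisation of 11 with gain of aromaticity should deliver hydroquinone 12 irreversibly. The closest known reaction type is the thermal ring expansion of 4-alkenyl-4-hydroxycyclobutenones to hydroquinones (Moore rearrangement). No stereocentre is created and the one stereocentre of 9 is destroyed. The step needs outward rotation of OH, which its donor character secures, and dilute oxygen-free conditions so that the ketene is not intercepted; the substitution pattern is fixed by the connectivity of 9, and any adventitious air oxidation only advances material to 13.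

**Step 6**
Reactants: 12 3,6-bis[4-(benzyloxy)phenyl]-2-methoxybenzene-1,4-diol
Product: 13 3,6-bis[4-(benzyloxy)phenyl]-2-methoxy-1,4-benzoquinone
Conditions: Ag2O, Na2SO4, Et2O/CH2Cl2, rt
Reagents that add atoms: none
Why: Ag2O is a mild two-electron oxidant that should convert the electron-rich p-hydroquinone to the quinone without touching the benzyl ethers (hydroquinone-to-quinone oxidation).

**Step 7**
Reactants: 13 3,6-bis[4-(benzyloxy)phenyl]-2-methoxy-1,4-benzoquinone
Product: 14 3,6-bis[4-(benzyloxy)phenyl]-2-hydroxy-1,4-benzoquinone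
Conditions: 1 M NaOH, THF/H2O, rt, Ar; then 1 M HCl to pH 2
Reagents that add atoms: sodium hydroxide, [Na+].[OH-]
Why: Saponification of the vinylogous methyl ester by addition–elimination of hydroxide at C2 is driven by formation of the delocalised hydroxyquinone anion, which is deactivated towards further nucleophilic attack, and the benzyl ethers are stable to base.

**Step 8**
Reactants: 14 3,6-bis[4-(benzyloxy)phenyl]-2-hydroxy-1,4-benzoquinone
Product: 15 2-acetoxy-3,6-bis[4-(benzyloxy)phenyl]-1,4-benzoquinone
Conditions: Ac2O, pyridine, CH2Cl2, 0 °C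
Reagents that add atoms: acetic anhydride, CC(=O)OC(C)=O
Why: O-acylation of the acidic enolic hydroxyl, the only free OH in 14, with acetic anhydride and pyridine should give the enol acetate under cold, mild conditions.

**Step 9**
Reactants: 15 2-acetoxy-3,6-bis[4-(benzyloxy)phenyl]-1,4-benzoquinone
Product: 16 neonambiquinone A (2-acetoxy-3,6-bis(4-hydroxyphenyl)-1,4-benzoquinone)
Conditions: BCl3 (5 equiv), C6HMe5 (6 equiv), CH2Cl2, −78 °C; cold pH 7 phosphate buffer
Reagents that add atoms: none
Why: Lewis-acid debenzylation with BCl3 at −78 °C, in which pentamethylbenzene traps the benzyl cation by Friedel–Crafts alkylation without coordinating boron, cleaves aryl benzyl ethers under conditions that esters tolerate, and a cold buffered quench should protect the labile enol acetate.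

**Compound list**
1 | 1-(benzyloxy)-4-bromobenzene | Brc1ccc(OCc2ccccc2)cc1 | starting material
2 | dimethyl squarate (3,4-dimethoxycyclobut-3-ene-1,2-dione) | COC1=C(OC)C(=O)C1=O | starting material
3 | [4-(benzyloxy)phenyl]lithium | [Li]c1ccc(OCc2ccccc2)cc1 | intermediate
4 | 4-[4-(benzyloxy)phenyl]-4-hydroxy-2,3-dimethoxycyclobut-2-en-1-one (racemic) | COC1=C(OC)C(O)(c2ccc(OCc3ccccc3)cc2)C1=O | intermediate
5 | 3-[4-(benzyloxy)phenyl]-4-methoxycyclobut-3-ene-1,2-dione | COC1=C(c2ccc(OCc3ccccc3)cc2)C(=O)C1=O | intermediate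
6 | 4'-(benzyloxy)acetophenone | CC(=O)c1ccc(OCc2ccccc2)cc1 | starting material
7 | N'-{(1E)-1-[4-(benzyloxy)phenyl]ethylidene}-2,4,6-triisopropylbenzenesulfonohydrazide | C/C(=N\NS(=O)(=O)c1c(C(C)C)cc(C(C)C)cc1C(C)C)c1ccc(OCc2ccccc2)cc1 | intermediate
8 | 1-[4-(benzyloxy)phenyl]vinyllithium | [Li]C(=C)c1ccc(OCc2ccccc2)cc1 | intermediate
9 | 2-[4-(benzyloxy)phenyl]-4-{1-[4-(benzyloxy)phenyl]ethenyl}-4-hydroxy-3-methoxycyclobut-2-en-1-one (racemic) | O=C1C(c2ccc(OCc3ccccc3)cc2)=C(OC)C1(O)C(=C)c1ccc(OCc2ccccc2)cc1 | intermediate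
10 | (3Z)-2,5-bis[4-(benzyloxy)phenyl]-4-hydroxy-3-methoxyhexa-1,3,5-trien-1-one (dienylketene) | O=C=C(c1ccc(OCc2ccccc2)cc1)/C(OC)=C(O)\C(=C)c1ccc(OCc2ccccc2)cc1 | intermediate
11 | 2,5-bis[4-(benzyloxy)phenyl]-4-hydroxy-3-methoxycyclohexa-2,4-dien-1-one | O=C1CC(c2ccc(OCc3ccccc3)cc2)=C(O)C(OC)=C1c1ccc(OCc2ccccc2)cc1 | intermediate
12 | 3,6-bis[4-(benzyloxy)phenyl]-2-methoxybenzene-1,4-diol | COc1c(O)c(-c2ccc(OCc3ccccc3)cc2)cc(O)c1-c1ccc(OCc2ccccc2)cc1 | intermediate
13 | 3,6-bis[4-(benzyloxy)phenyl]-2-methoxy-1,4-benzoquinone | COC1=C(c2ccc(OCc3ccccc3)cc2)C(=O)C=C(c2ccc(OCc3ccccc3)cc2)C1=O | intermediate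
14 | 3,6-bis[4-(benzyloxy)phenyl]-2-hydroxy-1,4-benzoquinone | OC1=C(c2ccc(OCc3ccccc3)cc2)C(=O)C=C(c2ccc(OCc3ccccc3)cc2)C1=O | intermediate
15 | 2-acetoxy-3,6-bis[4-(benzyloxy)phenyl]-1,4-benzoquinone | CC(=O)OC1=C(c2ccc(OCc3ccccc3)cc2)C(=O)C=C(c2ccc(OCc3ccccc3)cc2)C1=O | intermediate
16 | neonambiquinone A (2-acetoxy-3,6-bis(4-hydroxyphenyl)-1,4-benzoquinone) | CC(=O)OC1=C(c2ccc(O)cc2)C(=O)C=C(c2ccc(O)cc2)C1=O | target

**Totals**
Total step count: 9. Longest linear sequence: 8 steps (steps 1, 2, 4, 5, 6, 7, 8, 9); step 3 is the side branch.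

**Steps most likely to fail**

1. Step 9 (final debenzylation). BCl3 may also act on the quinone: boron chelated between C1=O and the acetate oxygen could strip the acetyl group, and chloride or the arene scavenger could add at the unsubstituted C5. The fallback sets out from 15 and returns at 16. Hydrogenolysis (H2, Pd/C, EtOAc, rt) would remove both benzyl groups and reduce the quinone, giving 2,5-dihydroxy-3,6-bis(4-hydroxyphenyl)phenyl acetate F1. Without isolation, F1 would be re-oxidised under neutral conditions (Ag2O, or air) to 16. Acetyl migration to the neighbouring hydroxyl is possible in F1, but it is reversible and only the 2-acetate can be oxidised to a p-quinone, so the oxidation should drain the mixture towards 16.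

2. Step 7 (hydrolysis of the methoxyquinone). Hydroxide may add to the unsubstituted C5 in a conjugate sense, followed by redox exchange with unreacted quinone, instead of displacing methoxide at C2; the hydroxyquinone may also degrade in alkali. The fallback replaces the methyl group by a tert-butyl group that is removed with acid. It sets out from aryllithium 3 (made from 1 as in step 1) and returns at 14.
   - Aryllithium 3 is added at −78 °C to di-tert-butyl squarate F2 (purchased), giving 4-[4-(benzyloxy)phenyl]-2,3-di-tert-butoxy-4-hydroxycyclobut-2-en-1-one F3 as its lithium alkoxide.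
   - Trifluoroacetic anhydride at −78 °C and aqueous work-up convert F3 to 3-[4-(benzyloxy)phenyl]-4-tert-butoxycyclobut-3-ene-1,2-dione F4. The hydroxyl leaves as trifluoroacetate and one tert-butoxy group as tert-butanol.
   - Vinyllithium 8 is added as in step 4 to give 2-[4-(benzyloxy)phenyl]-4-{1-[4-(benzyloxy)phenyl]ethenyl}-3-tert-butoxy-4-hydroxycyclobut-2-en-1-one F5.
   - Thermolysis as in step 5 gives 3,6-bis[4-(benzyloxy)phenyl]-2-tert-butoxybenzene-1,4-diol F6, and Ag2O as in step 6 gives 3,6-bis[4-(benzyloxy)phenyl]-2-tert-butoxy-1,4-benzoquinone F7.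
   - TFA in CH2Cl2 at rt cleaves the tert-butyl vinylogous ester as 2-methylpropene and leaves the aryl benzyl ethers, giving 14. Any earlier thermal loss of the tert-butyl group would still lead to 14 after oxidation.

3. Step 4 (Shapiro generation and addition of the vinyllithium). The dianion may fragment incompletely or the vinyllithium may be protonated to the styrene, so that residual base or too little nucleophile meets 5. The vinyllithium may also attack the methoxy-bearing carbon in a conjugate addition–elimination. The fallback makes the same nucleophile cleanly at low temperature by halogen–lithium exchange. It sets out from ketone 6 and returns at 8, which then adds to 5 as in step 4.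
   - Hydrazine hydrate in EtOH at reflux gives (E)-{1-[4-(benzyloxy)phenyl]ethylidene}hydrazine F8.
   - Iodine and tetramethylguanidine in Et2O (Barton vinyl iodide synthesis) give 1-(benzyloxy)-4-(1-iodovinyl)benzene F9.
   - t-BuLi (2 equiv) in THF/Et2O at −78 °C gives 8 free of sulfinate and of unreacted alkyllithium.

**Further compounds**
F1 | step 9 | 2,5-dihydroxy-3,6-bis(4-hydroxyphenyl)phenyl acetate | CC(=O)Oc1c(O)c(-c2ccc(O)cc2)cc(O)c1-c1ccc(O)cc1
F2 | step 7 | di-tert-butyl squarate (3,4-di-tert-butoxycyclobut-3-ene-1,2-dione, purchased) | CC(C)(C)OC1=C(OC(C)(C)C)C(=O)C1=O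
F3 | step 7 | 4-[4-(benzyloxy)phenyl]-2,3-di-tert-butoxy-4-hydroxycyclobut-2-en-1-one (racemic) | CC(C)(C)OC1=C(OC(C)(C)C)C(O)(c2ccc(OCc3ccccc3)cc2)C1=O
F4 | step 7 | 3-[4-(benzyloxy)phenyl]-4-tert-butoxycyclobut-3-ene-1,2-dione | CC(C)(C)OC1=C(c2ccc(OCc3ccccc3)cc2)C(=O)C1=O
F5 | step 7 | 2-[4-(benzyloxy)phenyl]-4-{1-[4-(benzyloxy)phenyl]ethenyl}-3-tert-butoxy-4-hydroxycyclobut-2-en-1-one (racemic) | O=C1C(c2ccc(OCc3ccccc3)cc2)=C(OC(C)(C)C)C1(O)C(=C)c1ccc(OCc2ccccc2)cc1
F6 | step 7 | 3,6-bis[4-(benzyloxy)phenyl]-2-tert-butoxybenzene-1,4-diol | CC(C)(C)Oc1c(O)c(-c2ccc(OCc3ccccc3)cc2)cc(O)c1-c1ccc(OCc2ccccc2)cc1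
F7 | step 7 | 3,6-bis[4-(benzyloxy)phenyl]-2-tert-butoxy-1,4-benzoquinone | CC(C)(C)OC1=C(c2ccc(OCc3ccccc3)cc2)C(=O)C=C(c2ccc(OCc3ccccc3)cc2)C1=O
F8 | step 4 | (E)-{1-[4-(benzyloxy)phenyl]ethylidene}hydrazine | C/C(=N\N)c1ccc(OCc2ccccc2)cc1
F9 | step 4 | 1-(benzyloxy)-4-(1-iodovinyl)benzene | C=C(I)c1ccc(OCc2ccccc2)cc1
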